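The readings were computed for an exercise, noise included.

More reagent buys no visible gain in the earlier runs: at 40.0 h the noon run, with 0.75 equiv, reads 23.7% and the midnight run, with 0.34 equiv, reads 23.0%, a gap smaller than the scatter of 1 percentage point. So I reckon with substrate and time, and I follow the fraction left, not the fraction made.

| setting | winter | midnight | noon | north-east | north | east | west |
|---|---|---|---|---|---|---|---|
| substrate | 0.050 M | 0.050 M | 0.050 M | 0.050 M | 0.050 M | 0.050 M | 0.050 M |
| reagent | 0.50 equiv | 0.34 equiv | 0.75 equiv | 0.500 equiv | 0.500 equiv (fed, over 1.25 d) | 0.500 equiv | 0.500 equiv |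
| free catalyst | 0.5 mol% | 0.5 mol% | 0.5 mol% | 0.5 mol% | 0.5 mol% | 0.5 mol% | 0.5 mol% |
| impurity | 0.15 mM | 0.15 mM | 0.15 mM | 0.15 mM | 0.15 mM | 0.15 mM | 0.15 mM |
| remark | run made earlier | run made earlier | run made earlier | a single well-mixed tank run continuously and read at steady state, 12.5 d in it on average | a stirred flask in which reagent is dosed at a steady rate over 1.25 d without added volume, worked up at 2.5 d | a single well-mixed tank run continuously and read at steady state, 2.5 d in it on average | everything together in a closed stirred flask, run for 2.5 d |
| time |  |  |  |  | 2.5 d |  | 2.5 d |

| run | time / h | product / % |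
|---|---|---|
| winter | 5.00 | 3.6 |
| winter | 10.0 | 7.6 |
| winter | 15.0 | 7.7 |
| winter | 20.0 | 12.3 |
| winter | 25.0 | 17.6 |
| winter | 30.0 | 17.1 |
| winter | 40.0 | 21.9 |
| midnight | 3.00 | 2.0 |
| midnight | 4.00 | 4.7 |
| midnight | 6.00 | 6.4 |
| midnight | 10.0 | 6.9 |
| midnight | 15.0 | 11.4 |
| midnight | 25.0 | 15.1 |
| midnight | 40.0 | 23.0 |
| noon | 5.00 | 5.9 |
| noon | 10.0 | 6.4 |
| noon | 15.0 | 8.9 |
| noon | 20.0 | 15.2 |
| noon | 25.0 | 14.0 |
| noon | 30.0 | 18.7 |
| noon | 40.0 | 23.7 |

(scatter of a reading: 1 percentage point)

- the stated concentrations are those of everything mixed, before any reaction; amounts are the same in each set-up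
- what was read earlier has a scatter of 1 percentage point, one standard deviation
- the feed brings no volume worth counting
- the earlier runs were made in a closed, stirred flask

- the set-up with the highest amount of product at the outlet or at the end, in percent of the substrate put in ("none" if the first two lie within 2 percentage points) (north-east / north / east / west / none)
- amount of product at the outlet or at the end, in percent of the substrate put in, north-east
- amount of product at the outlet or at the end, in percent of the substrate put in, north
- amount of product at the outlet or at the end, in percent of the substrate put in, east
- amount of product at the outlet or at the end, in percent of the substrate put in, west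

Averaged, the last readings of the winter, midnight and noon runs leave 77.1% of the substrate, which reads as a first-order constant of 0.156 d⁻¹, with the scatter of those readings in it. Over 2.5 d this constant gives 0.389; I call constant times time in the vessel, average time in a tank, the reach, the Damköhler number.

I start with the main step in the closed flask, west. The fraction left is one over the exponential of the reach, 67.8%, so west makes 32.2%, less than the reagent charge allows.

Next I add back-mixing. In a tank the fraction left is one over one plus the reach, 72.0%, so east, with 2.5 d in the tank on average, makes 28.0% by my reckoning, less than west.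

Then I add the reagent. The north-east tank has a reach of 1.95, and the tank rule alone gives 66.1%. That is more than 0.500 equiv can supply, if one reagent serves one substrate. As the limiting reagent in north-east, I expect it to hold the product near half of the substrate, so I write about half for north-east, my best set-up.

Last comes the dosing in north. Over the 1.25 d of the feed in north the rule uses 17.7% of the substrate, less than the 0.500 equiv dosed, so I expect the dosing to cost little and put north a little under west.

The forecast, with figures slightly different from mine, has north-east best at 48%, with 32% for north, 29% for east and 33% for west, and it warns: “Any slow catalyst death is the main risk for the long tank.”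

The flask gives north-east best at 48.9%, then west at 32.1%, north at 30.3% and east at 28.8%.

    catalyst intermediate C ⇌ released group + catalyst intermediate D (K = 0.0179 M, k = 6.48 h⁻¹)
    reagent + catalyst intermediate A ⇌ catalyst intermediate B (K = 110 L mol⁻¹, k = 26800 L mol⁻¹ h⁻¹)
    2 free catalyst → spent catalyst B (k = 85.3 L mol⁻¹ h⁻¹)
    catalyst intermediate D → free catalyst + product (k = 13.3 h⁻¹)
    catalyst intermediate B → catalyst intermediate C (k = 25.5 h⁻¹)
    substrate + free catalyst → catalyst intermediate A (k = 403 L mol⁻¹ h⁻¹)
    free catalyst + impurity → spent catalyst A (k = 17100 L mol⁻¹ h⁻¹)

Taking away the reaction of two free catalyst to spent catalyst B makes no difference to the north-east outlet. The reach carries over to the east tank, where the tank rule leaves 72.0% and the substrate stands at 71.0% of its charge.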